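## Retrosynthetic overview

1. Arteminorin C comes from its tri-O-benzyl ether by one global hydrogenolysis at the end.
2. Both pyranone rings (B and C) are cut at their aryl–oxygen bonds, O1–C8a and O1'–C8a'. The forward step is a twofold dehydrogenative C–H lactonisation of an unsymmetrical 2,3-bis(arylidene)succinic acid. The succinate C2–C3 bond is already the C3–C3' link.
3. The diacid comes from a Stobbe condensation of O-benzylsyringaldehyde with an arylidenesuccinate. That ester comes from a PBu3-mediated Wittig reaction of 3,4-dibenzyloxybenzaldehyde with dimethyl maleate.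
4. Ring order: benzene rings A (isofraxidin half) and D (esculetin half) are bought. Pyranone C (esculetin half) closes first and pyranone B (isofraxidin half) second, in the same flask.

Assumption: the target has no stereocentre and its C3–C3' axis (flanked only by H and C=O) rotates freely, so it is achiral and there is no enantiomer to select; both O-benzylated aldehydes are taken as inexpensive catalogue compounds.

## Route

Step 1
Reactants: 1 3,4-bis(benzyloxy)benzaldehyde; 2 dimethyl maleate
Product: 4 dimethyl (2E)-2-{[3,4-bis(benzyloxy)phenyl]methylidene}butanedioate, via tributylphosphonium ylide 3 (not isolated)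
Conditions: PBu3 (1.3 equiv), 2 (1.3 equiv), THF, 25 → 50 °C, 16 h
Reagents that add atoms: none
Why: Phospha-Michael addition of PBu3 to the maleate and a proton shift give the ester-stabilised ylide 3, whose Wittig olefination of 1 gives the E-arylidenesuccinate diester in one operation; no stereocentre is formed.

Step 2
Reactants: 4 dimethyl (2E)-2-{[3,4-bis(benzyloxy)phenyl]methylidene}butanedioate; 5 4-(benzyloxy)-3,5-dimethoxybenzaldehyde
Product: 7 (2E,3E)-2-{[4-(benzyloxy)-3,5-dimethoxyphenyl]methylidene}-3-{[3,4-bis(benzyloxy)phenyl]methylidene}butanedioic acid, via Stobbe half-ester 6 (not isolated)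
Conditions: NaOMe (1.5 equiv), MeOH, reflux, 6 h; then 2 M aq NaOH, reflux, 8 h; then 2 M HCl to pH 2
Reagents that add atoms: sodium hydroxide, [Na+].[OH-]
Why: In this Stobbe condensation the CH2 enolate of 4 adds to the more electrophilic trialkoxy aldehyde, the alkoxide lactonises onto the conjugated ester and E1cB opening gives half-ester 6, which is saponified in the same pot; benzyl ethers are inert to base, and the E/Z ratio does not matter because step 3 re-equilibrates both alkenes.

Step 3
Reactants: 7 (2E,3E)-2-{[4-(benzyloxy)-3,5-dimethoxyphenyl]methylidene}-3-{[3,4-bis(benzyloxy)phenyl]methylidene}butanedioic acid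
Product: 10 7-(benzyloxy)-3-[6,7-bis(benzyloxy)-2-oxo-2H-chromen-3-yl]-6,8-dimethoxy-2H-chromen-2-one, via bis-Z diacid 8 (not isolated), via monocoumarin acid 9 (not isolated)
Conditions: riboflavin tetraacetate (10 mol %), MeCN/MeOH 1:1 (5 mM), 450 nm LED, Ar, 25 °C, 4 h; then O2 (1 atm), 450 nm LED, 25 °C, 36 h
Reagents that add atoms: none
Why: Proposed new method: twofold flavin-photocatalysed E-to-Z isomerisation and aerobic dehydrogenative C–H lactonisation of a 2,3-bis(arylidene)succinic acid. Triplet energy transfer from the excited flavin (about 50 kcal/mol) twists each styrenyl C=C and populates the isomers whose aryl ring lies cis to its own CO2H (drawn as 8). The same excited flavin (about +1.4 to +1.7 V vs SCE) then removes one electron from the alkoxy-rich arene/carboxylic acid pair. The carboxyl oxygen closes 6-endo on the ortho carbon that carries most of the hole: in ring D this is the unhindered site para to the 3-OBn group, and in ring A it is either of the two equivalent sites ortho/para to the OMe groups. Loss of a second electron and a proton rearomatises the ring, while O2 returns the reduced flavin and becomes H2O2. Only Z-configured units can reach the ring, so cyclisation drains the photostationary mixture; the more easily oxidised ring D closes first (9) and ring A second. Light at 450 nm, absorbed only by the flavin, and high dilution suppress the singlet 6π (fulgide-type) closure and dimerisation. The closest known reaction types are the flavin-catalysed isomerisation/oxidative cyclisation of simple β-substituted (E)-cinnamic acids to coumarins and the photoredox dehydrogenative lactonisation of 2-arylbenzoic acids; neither has been shown on α-branched, β-unsubstituted, cross-conjugated diacids or in a double sense.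

Step 4
Reactants: 10 7-(benzyloxy)-3-[6,7-bis(benzyloxy)-2-oxo-2H-chromen-3-yl]-6,8-dimethoxy-2H-chromen-2-one
Product: 11 arteminorin C, 3-(6,7-dihydroxy-2-oxo-2H-chromen-3-yl)-7-hydroxy-6,8-dimethoxy-2H-chromen-2-one
Conditions: H2 (1 atm), 10% Pd/C, THF/MeOH 2:1, 25 °C, 4 h
Reagents that add atoms: none
Why: Catalytic hydrogenolysis cleaves the three aryl benzyl ethers much faster than it touches the trisubstituted, aryl-conjugated lactone C=C bonds, and the methyl ethers and lactones are inert.

## Compound list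

1 | 3,4-bis(benzyloxy)benzaldehyde | O=Cc1ccc(OCc2ccccc2)c(OCc2ccccc2)c1 | starting material
2 | dimethyl maleate | COC(=O)/C=C\C(=O)OC | starting material
3 | dimethyl 2-(tributyl-λ5-phosphanylidene)butanedioate | CCCCP(CCCC)(CCCC)=C(CC(=O)OC)C(=O)OC | intermediate
4 | dimethyl (2E)-2-{[3,4-bis(benzyloxy)phenyl]methylidene}butanedioate | COC(=O)C/C(C(=O)OC)=C\c1ccc(OCc2ccccc2)c(OCc2ccccc2)c1 | intermediate
5 | 4-(benzyloxy)-3,5-dimethoxybenzaldehyde | COc1cc(C=O)cc(OC)c1OCc1ccccc1 | starting material
6 | (2E,3E)-2-{[3,4-bis(benzyloxy)phenyl]methylidene}-3-{[4-(benzyloxy)-3,5-dimethoxyphenyl]methylidene}-4-methoxy-4-oxobutanoic acid | COc1cc(/C=C(C(=O)OC)\C(C(=O)O)=C/c2ccc(OCc3ccccc3)c(OCc3ccccc3)c2)cc(OC)c1OCc1ccccc1 | intermediate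
7 | (2E,3E)-2-{[4-(benzyloxy)-3,5-dimethoxyphenyl]methylidene}-3-{[3,4-bis(benzyloxy)phenyl]methylidene}butanedioic acid | COc1cc(/C=C(C(=O)O)\C(C(=O)O)=C/c2ccc(OCc3ccccc3)c(OCc3ccccc3)c2)cc(OC)c1OCc1ccccc1 | intermediate
8 | (2Z,3Z)-2-{[4-(benzyloxy)-3,5-dimethoxyphenyl]methylidene}-3-{[3,4-bis(benzyloxy)phenyl]methylidene}butanedioic acid | COc1cc(/C=C(C(=O)O)/C(C(=O)O)=C/c2ccc(OCc3ccccc3)c(OCc3ccccc3)c2)cc(OC)c1OCc1ccccc1 | intermediate
9 | (2Z)-3-[4-(benzyloxy)-3,5-dimethoxyphenyl]-2-[6,7-bis(benzyloxy)-2-oxo-2H-chromen-3-yl]prop-2-enoic acid | COc1cc(/C=C(C(=O)O)/c2cc3cc(OCc4ccccc4)c(OCc4ccccc4)cc3oc2=O)cc(OC)c1OCc1ccccc1 | intermediate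
10 | 7-(benzyloxy)-3-[6,7-bis(benzyloxy)-2-oxo-2H-chromen-3-yl]-6,8-dimethoxy-2H-chromen-2-one | COc1cc2cc(-c3cc4cc(OCc5ccccc5)c(OCc5ccccc5)cc4oc3=O)c(=O)oc2c(OC)c1OCc1ccccc1 | intermediate
11 | arteminorin C | COc1cc2cc(-c3cc4cc(O)c(O)cc4oc3=O)c(=O)oc2c(OC)c1O | target

## Step count and risks

Total step count: 4. Longest linear sequence: 4.

**Risk 1, step 3 (the proposed reaction).**
- E-configured units may close C–C to 1-aryl-1,2-dihydronaphthalenes, by a radical-cation or a photochemical path.
- The sequence may stall at 9.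
- The flavin may strip benzyl groups oxidatively.

The fallback uses known chemistry only. It sets out from 7, comes back at 10, and removes the alkene-geometry problem by saturating first. H2 (1 atm) over Pd/C poisoned with 2,2'-bipyridyl in THF/MeOH reduces both C=C bonds and keeps the aryl benzyl ethers. This gives 2-{[4-(benzyloxy)-3,5-dimethoxyphenyl]methyl}-3-{[3,4-bis(benzyloxy)phenyl]methyl}butanedioic acid F1, a diastereomer mixture whose two centres are erased later. PhI(OCOCF3)2 (2.4 equiv) with BF3·OEt2 in CH2Cl2 at −20 °C is the established trivalent-iodine oxidative cyclisation of electron-rich 3-arylpropanoic acids to 3,4-dihydrocoumarins. It closes both lactones to 7-(benzyloxy)-3-[6,7-bis(benzyloxy)-2-oxo-3,4-dihydro-2H-chromen-3-yl]-6,8-dimethoxy-3,4-dihydro-2H-chromen-2-one F2. DDQ (2.5 equiv) in refluxing 1,4-dioxane then dehydrogenates both rings to 10.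

**Risk 2, step 2.**
- Methoxide may shift the double bond of 4 out of conjugation with the arene.
- The electron-rich aldehyde may react sluggishly.
- The hindered ester of 6 may resist hydrolysis.

The fallback sets out from 4 (with 5), comes back at 7, and separates C–C bond formation from elimination. LDA in THF at −78 °C, addition of 5 and a cold AcOH quench give the aldol dimethyl (3E)-2-{[4-(benzyloxy)-3,5-dimethoxyphenyl](hydroxy)methyl}-3-{[3,4-bis(benzyloxy)phenyl]methylidene}butanedioate F3 as a diastereomer mixture. MsCl/Et3N in CH2Cl2 at 0 °C gives its mesylate, dimethyl (3E)-2-{[4-(benzyloxy)-3,5-dimethoxyphenyl](methanesulfonyloxy)methyl}-3-{[3,4-bis(benzyloxy)phenyl]methylidene}butanedioate F4. DBU at 25 °C eliminates it (E1cB) to dimethyl (2E,3E)-2-{[4-(benzyloxy)-3,5-dimethoxyphenyl]methylidene}-3-{[3,4-bis(benzyloxy)phenyl]methylidene}butanedioate F5. LiOH in THF/H2O at 60 °C then gives 7.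

**Risk 3, step 1.**
- PBu3 may oligomerise the maleate faster than the ylide olefinates the electron-rich aldehyde.

The fallback sets out from 1 and comes back at 4. A classical Stobbe condensation of 1 with dimethyl succinate (NaOMe, MeOH, reflux) gives (3E)-4-[3,4-bis(benzyloxy)phenyl]-3-(methoxycarbonyl)but-3-enoic acid F6. Fischer esterification (MeOH, cat. H2SO4, reflux) converts it into 4.

## Further compounds

F1 | step 3 | 2-{[4-(benzyloxy)-3,5-dimethoxyphenyl]methyl}-3-{[3,4-bis(benzyloxy)phenyl]methyl}butanedioic acid (diastereomer mixture) | COc1cc(CC(C(=O)O)C(C(=O)O)Cc2ccc(OCc3ccccc3)c(OCc3ccccc3)c2)cc(OC)c1OCc1ccccc1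
F2 | step 3 | 7-(benzyloxy)-3-[6,7-bis(benzyloxy)-2-oxo-3,4-dihydro-2H-chromen-3-yl]-6,8-dimethoxy-3,4-dihydro-2H-chromen-2-one (diastereomer mixture) | COc1cc2CC(C3Cc4cc(OCc5ccccc5)c(OCc5ccccc5)cc4OC3=O)C(=O)Oc2c(OC)c1OCc1ccccc1
F3 | step 2 | dimethyl (3E)-2-{[4-(benzyloxy)-3,5-dimethoxyphenyl](hydroxy)methyl}-3-{[3,4-bis(benzyloxy)phenyl]methylidene}butanedioate (diastereomer mixture) | COC(=O)C(C(O)c1cc(OC)c(OCc2ccccc2)c(OC)c1)/C(C(=O)OC)=C\c1ccc(OCc2ccccc2)c(OCc2ccccc2)c1
F4 | step 2 | dimethyl (3E)-2-{[4-(benzyloxy)-3,5-dimethoxyphenyl](methanesulfonyloxy)methyl}-3-{[3,4-bis(benzyloxy)phenyl]methylidene}butanedioate (diastereomer mixture) | COC(=O)C(C(OS(C)(=O)=O)c1cc(OC)c(OCc2ccccc2)c(OC)c1)/C(C(=O)OC)=C\c1ccc(OCc2ccccc2)c(OCc2ccccc2)c1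
F5 | step 2 | dimethyl (2E,3E)-2-{[4-(benzyloxy)-3,5-dimethoxyphenyl]methylidene}-3-{[3,4-bis(benzyloxy)phenyl]methylidene}butanedioate | COc1cc(/C=C(C(=O)OC)\C(C(=O)OC)=C/c2ccc(OCc3ccccc3)c(OCc3ccccc3)c2)cc(OC)c1OCc1ccccc1
F6 | step 1 | (3E)-4-[3,4-bis(benzyloxy)phenyl]-3-(methoxycarbonyl)but-3-enoic acid | OC(=O)C/C(C(=O)OC)=C\c1ccc(OCc2ccccc2)c(OCc2ccccc2)c1
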